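## Retrosynthetic overview

1. Target 30 ⇐ macrocyclic hydroxy diene acid 28: a one-flask double asymmetric epoxidation, then carboxylate opening of the C10–C11 epoxide, closes the epoxide and the δ-lactone together and sets C4, C5, C10 and C11.
2. 28 ⇐ ynal 21: exo-selective nickel-catalysed reductive alkyne–aldehyde macrocyclisation (C1–C14) builds the 14-membered carbocycle first; C14 is then fixed by oxidation and CBS reduction.
3. 21 ⇐ ester 11 + iodo-enyne 17 by B-alkyl Suzuki coupling (C5–C6).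
4. 11 ⇐ allylic propanoate 7 by enantioselective boron-mediated Ireland–Claisen rearrangement (C8 and Cα in one step).
5. 7 ⇐ pent-4-yn-1-ol, AlMe3, (E)-1,4-dichlorobut-2-ene and sodium propanoate; 17 ⇐ pent-3-yn-1-ol and lithium acetylide. Ring order: carbocycle, then epoxide and lactone in the same flask.

Locants: ring carbons C1–C14 follow the target SMILES (C1 carries the exocyclic CH2, C4/C5 the epoxide, C8 the lactone side chain, C10 the lactone oxygen, C11 the tertiary OH, C14 the secondary OH); Cα and C20 are the lactone α-carbon and carbonyl.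

Assumption: the (R,R)-bromoborane is taken to give the (2S,3S) acid in step 4 (sense assigned by analogy, not verified); if the sense is opposite, the (S,S)-reagent is used and nothing else changes.

## Route

Step 1
Reactants: 1 pent-4-yn-1-ol
Product: 2 tert-butyldimethyl(pent-4-yn-1-yloxy)silane
Conditions: TBSCl, imidazole, CH2Cl2, 0 → 23 °C
Reagents that add atoms: tert-butyldimethylsilyl chloride, CC(C)(C)[Si](C)(C)Cl
Why: Standard silylation masks the future C14 oxygen through the aluminium, boron and palladium steps; no stereocentre is involved.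

Step 2
Reactants: 2 tert-butyldimethyl(pent-4-yn-1-yloxy)silane; 3 (E)-1,4-dichlorobut-2-ene
Product: 5 tert-butyl{[(4E,7E)-9-chloro-4-methylnona-4,7-dien-1-yl]oxy}dimethylsilane, via alkenyldimethylalane 4 (not isolated)
Conditions: AlMe3 (2 equiv), Cp2ZrCl2 (0.2 equiv), CH2Cl2, 0 → 23 °C; then 3 (4 equiv), Pd(PPh3)4 (3 mol %), THF, 23 °C
Reagents that add atoms: trimethylalane, C[Al](C)C
Why: Negishi zirconium-catalysed syn-carboalumination fixes the (E)-C10=C11 trisubstituted alkene, and the alkenylalane is allylated in the same flask by palladium-catalysed cross-coupling at the unhindered terminus of the π-allyl from the (E)-dichloride, the excess of 3 holding the reaction at mono-substitution.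

Step 3
Reactants: 5 tert-butyl{[(4E,7E)-9-chloro-4-methylnona-4,7-dien-1-yl]oxy}dimethylsilane; 6 sodium propanoate
Product: 7 (2E,5E)-9-(tert-butyldimethylsilyloxy)-6-methylnona-2,5-dien-1-yl propanoate
Conditions: EtCO2Na (1.5 equiv), Bu4NI (10 mol %), DMF, 50 °C
Reagents that add atoms: none
Why: SN2 displacement of the primary allylic chloride by carboxylate gives the (E)-allylic propanoate needed for the Claisen step without touching either alkene geometry.

Step 4
Reactants: 7 (2E,5E)-9-(tert-butyldimethylsilyloxy)-6-methylnona-2,5-dien-1-yl propanoate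
Product: 11 methyl (2S,3S)-3-[(2E)-6-(tert-butyldimethylsilyloxy)-3-methylhex-2-en-1-yl]-2-methylpent-4-enoate, via boron ketene acetal 8 (not isolated), via acyloxyborane 9 (not isolated), via carboxylic acid 10 (not isolated)
Conditions: (4R,5R)-2-bromo-1,3-bis[3,5-bis(trifluoromethyl)phenylsulfonyl]-4,5-diphenyl-1,3,2-diazaborolidine (1.2 equiv), Et3N (1.3 equiv), toluene/hexane, −78 °C, then −20 °C (several days); H2O work-up (bis-sulfonamide recovered); then TMSCHN2, MeOH/toluene, 0 °C
Reagents that add atoms: (trimethylsilyl)diazomethane, C[Si](C)(C)C=[N+]=[N-]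
Why: Corey's boron-mediated enantioselective Ireland–Claisen rearrangement: soft enolisation with Et3N in toluene/hexane gives the E(O) boron ketene acetal (methyl trans to O–B), which rearranges through a chair transition state with the (E)-allyl substituent equatorial to the 2,3-anti acid, the C2-symmetric bis-sulfonamide on boron selecting the enolate face and so setting C8 and Cα as (2S,3S), after which the crude acid is methylated without purification.

Step 5
Reactants: 12 pent-3-yn-1-ol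
Product: 13 5-bromopent-2-yne
Conditions: CBr4, PPh3, CH2Cl2, 0 °C
Reagents that add atoms: tetrabromomethane, BrC(Br)(Br)Br
Why: Appel bromination of a primary alcohol gives the bromide under neutral conditions that leave the alkyne alone.

Step 6
Reactants: 13 5-bromopent-2-yne
Product: 15 (E)-5-bromo-2-iodopent-2-ene, via alkenylzirconocene chloride 14 (not isolated)
Conditions: Cp2Zr(H)Cl (1.3 equiv), THF, 23 → 40 °C; then I2, 0 °C
Reagents that add atoms: iodine, II
Why: Hydrozirconation adds H and Zr syn across the 2-alkyne, the slight excess of hydride equilibrating zirconium to the less hindered methyl-bearing carbon, and iodinolysis with retention gives the (E)-2-iodoalkene that later becomes the (E)-C4=C5 alkene.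

Step 7
Reactants: 15 (E)-5-bromo-2-iodopent-2-ene; 16 lithium acetylide ethane-1,2-diamine complex
Product: 17 (E)-6-iodohept-5-en-1-yne
Conditions: DMSO, 10 → 23 °C
Reagents that add atoms: none
Why: SN2 alkylation of acetylide by a primary homoallylic bromide in DMSO (as in the standard preparation of 6-methylhept-5-en-1-yne) installs C1 and C15 and leaves the alkenyl iodide intact.

Step 8
Reactants: 11 methyl (2S,3S)-3-[(2E)-6-(tert-butyldimethylsilyloxy)-3-methylhex-2-en-1-yl]-2-methylpent-4-enoate; 17 (E)-6-iodohept-5-en-1-yne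
Product: 19 methyl (2S,3R,6E)-3-[(2E)-6-(tert-butyldimethylsilyloxy)-3-methylhex-2-en-1-yl]-2,6-dimethylundec-6-en-10-ynoate, via alkyl-9-BBN 18 (not isolated)
Conditions: 9-borabicyclo[3.3.1]nonane (9-BBN, 1.3 equiv), THF, 23 °C; then H2O, Cs2CO3 (3 equiv), 17 (1.2 equiv), Pd(dppf)Cl2 (5 mol %), AsPh3 (5 mol %), DMF, 23 °C
Reagents that add atoms: none
Why: B-alkyl Suzuki–Miyaura coupling: 9-BBN hydroborates only the monosubstituted vinyl group, excess borane is quenched with water before 17 is added so the terminal alkyne is untouched, and the alkenyl iodide couples with retention to give the (E)-C4=C5 alkene, C8 being unchanged (its descriptor becomes R only through a CIP priority change).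

Step 9
Reactants: 19 methyl (2S,3R,6E)-3-[(2E)-6-(tert-butyldimethylsilyloxy)-3-methylhex-2-en-1-yl]-2,6-dimethylundec-6-en-10-ynoate
Product: 20 methyl (2S,3R,6E)-3-[(2E)-6-hydroxy-3-methylhex-2-en-1-yl]-2,6-dimethylundec-6-en-10-ynoate
Conditions: Bu4NF, THF, 0 → 23 °C
Reagents that add atoms: none
Why: Fluoride cleaves the primary silyl ether selectively; the ester, alkyne and alkenes are inert.

Step 10
Reactants: 20 methyl (2S,3R,6E)-3-[(2E)-6-hydroxy-3-methylhex-2-en-1-yl]-2,6-dimethylundec-6-en-10-ynoate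
Product: 21 methyl (2S,3R,6E)-2,6-dimethyl-3-[(2E)-3-methyl-6-oxohex-2-en-1-yl]undec-6-en-10-ynoate
Conditions: Dess–Martin periodinane, CH2Cl2, 0 → 23 °C
Reagents that add atoms: none
Why: Dess–Martin oxidation gives the C14 aldehyde under neutral conditions without over-oxidation or alkene migration.

Step 11
Reactants: 21 methyl (2S,3R,6E)-2,6-dimethyl-3-[(2E)-3-methyl-6-oxohex-2-en-1-yl]undec-6-en-10-ynoate
Product: 23 methyl (2S)-2-[(1R,3E,7RS,11E)-7-hydroxy-4,12-dimethyl-8-methylidenecyclotetradeca-3,11-dien-1-yl]propanoate, via triethylsilyl ether 22 (not isolated)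
Conditions: Ni(cod)2 (20 mol %), 1,3-bis(2,6-diisopropylphenyl)-4,5-diphenyl-4,5-dihydroimidazolium tetrafluoroborate (20 mol %), KOtBu (20 mol %), Et3SiH (3 equiv), THF, 0.002 M, slow addition, 23 °C; then Bu4NF, THF
Reagents that add atoms: none
Why: Nickel-catalysed reductive alkyne–aldehyde coupling (Montgomery type): the very bulky carbene ligand steers C–C bond formation to the internal alkyne carbon, so the ring closes in the exo mode to the 14-membered carbocycle with the exocyclic methylene at C1, high dilution suppresses oligomers, and C14 is not controlled here because both epimers converge in steps 12 and 13.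

Step 12
Reactants: 23 methyl (2S)-2-[(1R,3E,7RS,11E)-7-hydroxy-4,12-dimethyl-8-methylidenecyclotetradeca-3,11-dien-1-yl]propanoate
Product: 24 methyl (2S)-2-[(1R,3E,11E)-4,12-dimethyl-8-methylidene-7-oxocyclotetradeca-3,11-dien-1-yl]propanoate
Conditions: Dess–Martin periodinane, CH2Cl2, 0 °C
Reagents that add atoms: none
Why: Oxidation of the allylic alcohol mixture to the single α-methylene ketone erases the uncontrolled C14 centre.

Step 13
Reactants: 24 methyl (2S)-2-[(1R,3E,11E)-4,12-dimethyl-8-methylidene-7-oxocyclotetradeca-3,11-dien-1-yl]propanoate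
Product: 26 methyl (2S)-2-[(1R,3E,7S,11E)-7-hydroxy-4,12-dimethyl-8-methylidenecyclotetradeca-3,11-dien-1-yl]propanoate, via catechol borate 25 (not isolated)
Conditions: (R)-1-methyl-3,3-diphenyltetrahydro-1H,3H-pyrrolo[1,2-c][1,3,2]oxazaborole (0.5 equiv), catecholborane (2 equiv), toluene, −78 °C; H2O work-up
Reagents that add atoms: none
Why: Corey–Bakshi–Shibata reduction: the (R)-oxazaborolidine treats the 1,1-disubstituted alkenyl group as the large and the C13 methylene as the small substituent and delivers hydride to give the (14S)-alcohol, the low temperature suppressing conjugate reduction and leaving the ester untouched.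

Step 14
Reactants: 26 methyl (2S)-2-[(1R,3E,7S,11E)-7-hydroxy-4,12-dimethyl-8-methylidenecyclotetradeca-3,11-dien-1-yl]propanoate
Product: 28 (2S)-2-[(1R,3E,7S,11E)-7-hydroxy-4,12-dimethyl-8-methylidenecyclotetradeca-3,11-dien-1-yl]propanoic acid, via lithium carboxylate 27 (not isolated)
Conditions: LiOH (5 equiv), THF/MeOH/H2O, 23 → 40 °C; then 1 M HCl to pH 4, 0 °C
Reagents that add atoms: lithium hydroxide, [Li+].[OH-]
Why: Saponification proceeds by acyl–oxygen cleavage faster than α-deprotonation, and the carboxylate once formed cannot enolise, so Cα is kept.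

Step 15
Reactants: 28 (2S)-2-[(1R,3E,7S,11E)-7-hydroxy-4,12-dimethyl-8-methylidenecyclotetradeca-3,11-dien-1-yl]propanoic acid
Product: 30 CNP0262409.2, via bis-epoxy acid 29 (not isolated)
Conditions: 1,2:4,5-di-O-isopropylidene-β-L-erythro-2,3-hexodiulo-2,6-pyranose (0.6 equiv), KHSO5 (as 2KHSO5·KHSO4·K2SO4, 3 equiv), K2CO3, Bu4NHSO4 (cat.), Na2B4O7/Na2EDTA buffer, MeCN/CH2(OMe)2/H2O, 0 °C; then KH2PO4 to pH 7.5, 35 °C
Reagents that add atoms: potassium peroxymonosulfate, OOS(=O)(=O)[O-].[K+]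
Why: Shi epoxidation with the L-fructose-derived ketone epoxidises both (E)-trisubstituted alkenes under catalyst control to the (4S,5S) and (10S,11S) epoxides (the electron-poorer 1,1-disubstituted allylic alkene is a poor substrate for this dioxirane), and at pH 7.5 the carboxylate then opens the C10–C11 epoxide by 6-exo SN2 attack at the secondary C10 with inversion (the known behaviour of 5,6-epoxy acids), giving the (10R)-lactone and the (11S)-tertiary alcohol, while the seven-membered mode onto C5 and acid-catalysed ether formation from the C14 hydroxyl are avoided at this pH.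

## Compound list

1 | pent-4-yn-1-ol | C#CCCCO | starting material
2 | tert-butyldimethyl(pent-4-yn-1-yloxy)silane | C#CCCCO[Si](C)(C)C(C)(C)C | intermediate
3 | (E)-1,4-dichlorobut-2-ene | ClC/C=C/CCl | starting material
4 | (E)-[5-(tert-butyldimethylsilyloxy)-2-methylpent-1-en-1-yl]dimethylalane | C[Al](C)/C=C(\C)CCCO[Si](C)(C)C(C)(C)C | intermediate (not isolated)
5 | tert-butyl{[(4E,7E)-9-chloro-4-methylnona-4,7-dien-1-yl]oxy}dimethylsilane | ClC/C=C/C/C=C(\C)CCCO[Si](C)(C)C(C)(C)C | intermediate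
6 | sodium propanoate | CCC(=O)[O-].[Na+] | starting material
7 | (2E,5E)-9-(tert-butyldimethylsilyloxy)-6-methylnona-2,5-dien-1-yl propanoate | CCC(=O)OC/C=C/C/C=C(\C)CCCO[Si](C)(C)C(C)(C)C | intermediate
8 | E(O) boron ketene acetal of 7 carrying the (4R,5R)-diazaborolidinyl group | C/C=C(/OB1N(S(=O)(=O)c2cc(cc(c2)C(F)(F)F)C(F)(F)F)[C@H](c2ccccc2)[C@@H](c2ccccc2)N1S(=O)(=O)c1cc(cc(c1)C(F)(F)F)C(F)(F)F)OC/C=C/C/C=C(\C)CCCO[Si](C)(C)C(C)(C)C | intermediate (not isolated)
9 | (2S,3S)-acyloxyborane (boron carboxylate of acid 10) | O=C(OB1N(S(=O)(=O)c2cc(cc(c2)C(F)(F)F)C(F)(F)F)[C@H](c2ccccc2)[C@@H](c2ccccc2)N1S(=O)(=O)c1cc(cc(c1)C(F)(F)F)C(F)(F)F)[C@@H](C)[C@H](C=C)C/C=C(\C)CCCO[Si](C)(C)C(C)(C)C | intermediate (not isolated)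
10 | (2S,3S)-3-[(2E)-6-(tert-butyldimethylsilyloxy)-3-methylhex-2-en-1-yl]-2-methylpent-4-enoic acid | OC(=O)[C@@H](C)[C@H](C=C)C/C=C(\C)CCCO[Si](C)(C)C(C)(C)C | intermediate (not isolated)
11 | methyl (2S,3S)-3-[(2E)-6-(tert-butyldimethylsilyloxy)-3-methylhex-2-en-1-yl]-2-methylpent-4-enoate | COC(=O)[C@@H](C)[C@H](C=C)C/C=C(\C)CCCO[Si](C)(C)C(C)(C)C | intermediate
12 | pent-3-yn-1-ol | CC#CCCO | starting material
13 | 5-bromopent-2-yne | CC#CCCBr | intermediate
14 | (E)-(5-bromopent-2-en-2-yl)chlorobis(cyclopentadienyl)zirconium | Cl[Zr](C1C=CC=C1)(C1C=CC=C1)/C(C)=C/CCBr | intermediate (not isolated)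
15 | (E)-5-bromo-2-iodopent-2-ene | BrCC/C=C(/I)C | intermediate
16 | lithium acetylide ethane-1,2-diamine complex | [Li+].[C-]#C.NCCN | starting material
17 | (E)-6-iodohept-5-en-1-yne | C#CCC/C=C(/I)C | intermediate
18 | methyl (2S,3R,5E)-3-[2-(9-borabicyclo[3.3.1]nonan-9-yl)ethyl]-9-(tert-butyldimethylsilyloxy)-2,6-dimethylnon-5-enoate | COC(=O)[C@@H](C)[C@H](CCB1C2CCCC1CCC2)C/C=C(\C)CCCO[Si](C)(C)C(C)(C)C | intermediate (not isolated)
19 | methyl (2S,3R,6E)-3-[(2E)-6-(tert-butyldimethylsilyloxy)-3-methylhex-2-en-1-yl]-2,6-dimethylundec-6-en-10-ynoate | COC(=O)[C@@H](C)[C@H](CC/C(C)=C/CCC#C)C/C=C(\C)CCCO[Si](C)(C)C(C)(C)C | intermediate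
20 | methyl (2S,3R,6E)-3-[(2E)-6-hydroxy-3-methylhex-2-en-1-yl]-2,6-dimethylundec-6-en-10-ynoate | COC(=O)[C@@H](C)[C@H](CC/C(C)=C/CCC#C)C/C=C(\C)CCCO | intermediate
21 | methyl (2S,3R,6E)-2,6-dimethyl-3-[(2E)-3-methyl-6-oxohex-2-en-1-yl]undec-6-en-10-ynoate | COC(=O)[C@@H](C)[C@H](CC/C(C)=C/CCC#C)C/C=C(\C)CCC=O | intermediate
22 | methyl (2S)-2-[(1R,3E,7RS,11E)-4,12-dimethyl-8-methylidene-7-(triethylsilyloxy)cyclotetradeca-3,11-dien-1-yl]propanoate | COC(=O)[C@@H](C)[C@@H]1CC/C(C)=C/CCC(=C)C(O[Si](CC)(CC)CC)CC/C(C)=C/C1 | intermediate (not isolated)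
23 | methyl (2S)-2-[(1R,3E,7RS,11E)-7-hydroxy-4,12-dimethyl-8-methylidenecyclotetradeca-3,11-dien-1-yl]propanoate | COC(=O)[C@@H](C)[C@@H]1CC/C(C)=C/CCC(=C)C(O)CC/C(C)=C/C1 | intermediate
24 | methyl (2S)-2-[(1R,3E,11E)-4,12-dimethyl-8-methylidene-7-oxocyclotetradeca-3,11-dien-1-yl]propanoate | COC(=O)[C@@H](C)[C@@H]1CC/C(C)=C/CCC(=C)C(=O)CC/C(C)=C/C1 | intermediate
25 | methyl (2S)-2-[(1R,3E,7S,11E)-7-(1,3,2-benzodioxaborol-2-yloxy)-4,12-dimethyl-8-methylidenecyclotetradeca-3,11-dien-1-yl]propanoate | COC(=O)[C@@H](C)[C@@H]1CC/C(C)=C/CCC(=C)[C@@H](OB2Oc3ccccc3O2)CC/C(C)=C/C1 | intermediate (not isolated)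
26 | methyl (2S)-2-[(1R,3E,7S,11E)-7-hydroxy-4,12-dimethyl-8-methylidenecyclotetradeca-3,11-dien-1-yl]propanoate | COC(=O)[C@@H](C)[C@@H]1CC/C(C)=C/CCC(=C)[C@@H](O)CC/C(C)=C/C1 | intermediate
27 | lithium (2S)-2-[(1R,3E,7S,11E)-7-hydroxy-4,12-dimethyl-8-methylidenecyclotetradeca-3,11-dien-1-yl]propanoate | [Li+].[O-]C(=O)[C@@H](C)[C@@H]1CC/C(C)=C/CCC(=C)[C@@H](O)CC/C(C)=C/C1 | intermediate (not isolated)
28 | (2S)-2-[(1R,3E,7S,11E)-7-hydroxy-4,12-dimethyl-8-methylidenecyclotetradeca-3,11-dien-1-yl]propanoic acid | OC(=O)[C@@H](C)[C@@H]1CC/C(C)=C/CCC(=C)[C@@H](O)CC/C(C)=C/C1 | intermediate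
29 | (2S)-2-[(1R,3S,4S,7S,11S,12S)-3,4:11,12-diepoxy-7-hydroxy-4,12-dimethyl-8-methylidenecyclotetradecan-1-yl]propanoic acid | OC(=O)[C@@H](C)[C@@H]1CC[C@]2(C)O[C@H]2CCC(=C)[C@@H](O)CC[C@]2(C)O[C@H]2C1 | intermediate (not isolated)
30 | CNP0262409.2: 14-membered carbocycle with exocyclic methylene at C1, (4S,5S)-epoxide, (8R,10R,αS)-α-methyl-δ-lactone, (11S)-tertiary and (14S)-secondary alcohols | C=C1CC[C@@H]2O[C@@]2(C)CC[C@@H]2C[C@@H](OC(=O)[C@H]2C)[C@@](C)(O)CC[C@@H]1O | target

## Step count and risks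

Total step count: 15. Longest linear sequence: 12 (steps 1–4 and 8–15); steps 5–7 make fragment 17.

**Step 15 (one-flask double epoxidation and lactonisation).** The ring conformation may override the ketone catalyst at one of the two alkenes, or the C14 hydroxyl may open the C10–C11 epoxide. The fallback puts both epoxides in on the open chain, where the catalyst alone decides, and closes the lactone last. It sets out from 19. The same L-fructose-derived ketone and KHSO5 give the bis-epoxy ester F1. Bu4NF gives the alcohol F2 and Dess–Martin oxidation the ynal F3. The nickel-catalysed exo reductive macrocyclisation of step 11 gives the triethylsilyl ether F4 and, after Bu4NF, the carbinol F5 as C14 epimers. Dess–Martin oxidation gives the enone F6, and the reduction of step 13 gives, through the catechol borate F7, the (14S)-carbinol F8. LiOH gives the lithium carboxylate F9, which on bringing to pH 7.5 with dilute HCl is the acid 29; it lactonises to 30 as in step 15. The fallback comes back to the route at 29.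

**Step 11 (exo-selective nickel macrocyclisation).** The endo mode (15-membered ring with an endocyclic alkene) or oligomerisation may win. The fallback is a Nozaki–Hiyama–Kishi macrocyclisation of a 2-iodoalkene. It sets out from 19. 9-Iodo-9-borabicyclo[3.3.1]nonane adds across the terminal alkyne to give the iodoalkenylborane F10, and AcOH protonolysis gives the 2-iodo-1-alkene F11. Bu4NF gives the alcohol F12 and Dess–Martin oxidation the iodo aldehyde F13. CrCl2 (10 equiv) with NiCl2 (2 mol %) in DMSO/THF at 0.002 M closes the C1–C14 bond. The fallback comes back to the route at 23, whose C14 epimers converge as before.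

**Step 2 (palladium-catalysed allylation with the bifunctional dichloride).** Double coupling, or β-chloride elimination to butadiene, may consume the alkenylalane. The fallback builds C6–C8 stepwise by copper-mediated alkynylation. It sets out from 2. The same carboalumination gives 4, which is quenched with paraformaldehyde to the aluminium alkoxide F14; work-up gives the (E)-allylic alcohol F15. MsCl/Et3N gives the mesylate F16, displaced in the same flask by LiCl to the allylic chloride F17. Propargyl alcohol with CuI, K2CO3 and NaI in DMF gives the enynol F18. NaAlH2(OCH2CH2OMe)2 in THF reduces the propargylic alcohol to the (2E,5E)-dienol F19. Propanoyl chloride and pyridine give the propanoate, and the fallback comes back to the route at 7.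

## Further compounds

F1 | step 15 | methyl (2S,3R)-bis-epoxy ester, open chain, tert-butyldimethylsilyl ether (both epoxides S,S) | COC(=O)[C@@H](C)[C@H](CC[C@]1(C)O[C@H]1CCC#C)C[C@@H]1O[C@@]1(C)CCCO[Si](C)(C)C(C)(C)C
F2 | step 15 | open-chain bis-epoxy ester, primary alcohol | COC(=O)[C@@H](C)[C@H](CC[C@]1(C)O[C@H]1CCC#C)C[C@@H]1O[C@@]1(C)CCCO
F3 | step 15 | open-chain bis-epoxy ester, ynal | COC(=O)[C@@H](C)[C@H](CC[C@]1(C)O[C@H]1CCC#C)C[C@@H]1O[C@@]1(C)CCC=O
F4 | step 15 | macrocyclic bis-epoxy ester, C14 triethylsilyl ether (C14 epimers) | COC(=O)[C@@H](C)[C@@H]1CC[C@]2(C)O[C@H]2CCC(=C)C(O[Si](CC)(CC)CC)CC[C@]2(C)O[C@H]2C1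
F5 | step 15 | macrocyclic bis-epoxy ester, C14 carbinol (C14 epimers) | COC(=O)[C@@H](C)[C@@H]1CC[C@]2(C)O[C@H]2CCC(=C)C(O)CC[C@]2(C)O[C@H]2C1
F6 | step 15 | macrocyclic bis-epoxy ester, C14 ketone | COC(=O)[C@@H](C)[C@@H]1CC[C@]2(C)O[C@H]2CCC(=C)C(=O)CC[C@]2(C)O[C@H]2C1
F7 | step 15 | macrocyclic bis-epoxy ester, (14S)-catechol borate | COC(=O)[C@@H](C)[C@@H]1CC[C@]2(C)O[C@H]2CCC(=C)[C@@H](OB2Oc3ccccc3O2)CC[C@]2(C)O[C@H]2C1
F8 | step 15 | macrocyclic bis-epoxy ester, (14S)-carbinol | COC(=O)[C@@H](C)[C@@H]1CC[C@]2(C)O[C@H]2CCC(=C)[C@@H](O)CC[C@]2(C)O[C@H]2C1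
F9 | step 15 | lithium salt of bis-epoxy acid 29 | [Li+].[O-]C(=O)[C@@H](C)[C@@H]1CC[C@]2(C)O[C@H]2CCC(=C)[C@@H](O)CC[C@]2(C)O[C@H]2C1
F10 | step 11 | (Z)-2-iodoalkenyl-9-borabicyclo[3.3.1]nonane adduct of 19 | COC(=O)[C@@H](C)[C@H](CC/C(C)=C/CCC(/I)=C/B1C2CCCC1CCC2)C/C=C(\C)CCCO[Si](C)(C)C(C)(C)C
F11 | step 11 | methyl (2S,3R,6E)-3-[(2E)-6-(tert-butyldimethylsilyloxy)-3-methylhex-2-en-1-yl]-10-iodo-2,6-dimethylundeca-6,10-dienoate | COC(=O)[C@@H](C)[C@H](CC/C(C)=C/CCC(I)=C)C/C=C(\C)CCCO[Si](C)(C)C(C)(C)C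
F12 | step 11 | methyl (2S,3R,6E)-3-[(2E)-6-hydroxy-3-methylhex-2-en-1-yl]-10-iodo-2,6-dimethylundeca-6,10-dienoate | COC(=O)[C@@H](C)[C@H](CC/C(C)=C/CCC(I)=C)C/C=C(\C)CCCO
F13 | step 11 | methyl (2S,3R,6E)-10-iodo-2,6-dimethyl-3-[(2E)-3-methyl-6-oxohex-2-en-1-yl]undeca-6,10-dienoate | COC(=O)[C@@H](C)[C@H](CC/C(C)=C/CCC(I)=C)C/C=C(\C)CCC=O
F14 | step 2 | dimethylaluminium (E)-6-(tert-butyldimethylsilyloxy)-3-methylhex-2-en-1-olate | C[Al](C)OC/C=C(\C)CCCO[Si](C)(C)C(C)(C)C
F15 | step 2 | (E)-6-(tert-butyldimethylsilyloxy)-3-methylhex-2-en-1-ol | OC/C=C(\C)CCCO[Si](C)(C)C(C)(C)C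
F16 | step 2 | (E)-6-(tert-butyldimethylsilyloxy)-3-methylhex-2-en-1-yl methanesulfonate | CS(=O)(=O)OC/C=C(\C)CCCO[Si](C)(C)C(C)(C)C
F17 | step 2 | tert-butyl{[(E)-6-chloro-4-methylhex-4-en-1-yl]oxy}dimethylsilane | ClC/C=C(\C)CCCO[Si](C)(C)C(C)(C)C
F18 | step 2 | (5E)-9-(tert-butyldimethylsilyloxy)-6-methylnon-5-en-2-yn-1-ol | OCC#CC/C=C(\C)CCCO[Si](C)(C)C(C)(C)C
F19 | step 2 | (2E,5E)-9-(tert-butyldimethylsilyloxy)-6-methylnona-2,5-dien-1-ol | OC/C=C/C/C=C(\C)CCCO[Si](C)(C)C(C)(C)C
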